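I began with an easy step: the balance of the starting material, the limiting reagent, since its 0.20 M stands below the reagent's 0.220 M in blue and 0.290 M in grey. Starting material that is gone is product or sits on the catalyst, so the gap, meaning the charge minus starting material minus product, lies between nothing and what I call the catalyst's toll, the catalyst charge over the starting material charge, 5.00%.

in all of them: starting material 0.20 M; free catalyst 10 mM
- midnight: reagent 0.32 M; run made earlier
- winter: reagent 0.46 M; run made earlier
- blue: reagent 0.220 M; time 6.0 h
- grey: reagent 0.290 M; time 6.0 h

| run | time / h | catalyst intermediate A / % | product / % | starting material / % | catalyst intermediate B / % |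
|---|---|---|---|---|---|
| midnight | 0.667 | 2.0 | 5.9 | 89.8 | 0 |
| midnight | 1.33 | 2.7 | 10.8 | 87.1 | 0 |
| midnight | 2.00 | 1.4 | 13.1 | 83.3 | 0 |
| midnight | 2.50 | 1.4 | 14.5 | 81.2 | 0 |
| midnight | 3.00 | 1.6 | 18.5 | 79.5 | 0 |
| winter | 0.250 | 2.1 | 2.7 | 94.3 | 1.9 |
| winter | 0.833 | 2.7 | 8.1 | 87.9 | 0.3 |
| winter | 1.33 | 2.5 | 13.3 | 84.8 | 2.2 |
| winter | 2.00 | 1.2 | 17.4 | 78.8 | 0.5 |
| winter | 3.00 | 0.1 | 21.6 | 74.0 | 1.2 |

(scatter of a reading: 1 percentage point)

- which of these there is most of at the end, counted by the starting material in it, blue (starting material / product / catalyst intermediate A / catalyst intermediate B)
- which of these there is most of at the end, counted by the starting material in it, grey (starting material / product / catalyst intermediate A / catalyst intermediate B)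
- the largest of these amounts at the end, in percent of the starting material charged, blue
- the largest of these amounts at the end, in percent of the starting material charged, grey

- the analysis behind the earlier runs scatters by 1 percentage point, standard deviation

At 3.00 h the gap read 2 percentage points in midnight and 4.4 points in winter, both below the toll.

For a ceiling, I noted that winter's product was 1.17 times midnight's for 1.44 times the reagent. I scaled midnight's last product reading down in proportion to the reagent, which is an estimate and no proved limit. I took product to keep rising to 6.0 h, subtracted that scaled product and midnight's gap, and got an estimated ceiling of 85.3% for blue and 81.2% for grey.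

For a floor, I used midnight, which is richer in reagent than either flask. Its starting material fell 3.8 points in its last 1.00 h. Held at that pace to 6.0 h, it reaches 68.1%. The pace was already slackening, and one more slackening by the same reading tightened my floor to 70.6%. Starting material therefore stays the largest amount in both flasks.

The forecast, 76% for blue and 73% for grey, stood inside my brackets and said “the starting material remains dominant in both runs”.

Blue ended with 80.8% of starting material and grey with 76.6%, the largest amount in each.

    reagent + catalyst intermediate A ⇌ catalyst intermediate B (K = 1.30 L mol⁻¹, k = 37.6 L mol⁻¹ h⁻¹)
    catalyst intermediate B ⇌ free catalyst + product (K = 4.27 M, k = 10.0 h⁻¹)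
    catalyst intermediate A → spent catalyst (k = 0.648 h⁻¹)
    starting material + free catalyst → catalyst intermediate A (k = 59.3 L mol⁻¹ h⁻¹)

In blue, 93.6% of the catalyst stood as spent catalyst at 6.00 h, and the gap came to 5 points, level with the toll. The flask like grey but charged with 0.050 M of starting material has a toll of 20.0%. With 22.4% of its catalyst still free, the part of that toll paid comes to 15.5% of the starting material charged, and its 29.2% of starting material and 55.2% of product leave a gap of 16 points.

The data are simulated with made-up constants, noise included.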